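## Retrosynthetic overview

1. Working back from the target: acetylation, O-desilylation, C7–OTf → C7–H and hydroboration of C1=C2 lead to a trans-octalin enol triflate. Li/NH3 reduction with enolate trapping and a Saegusa–Ito oxidation lead back to a 7-silyloxy-Δ1,7-octalin. Ring-closing metathesis (C1=C2) and a methylenation lead back to a monocyclic ring-B aldehyde.
2. Key disconnection: ring B is opened at C5–C6 and C9–C10 (retro-Diels–Alder). One piece is an acyclic 2-silyloxydiene, C6=C7(OSi)–C8(CH3)=C9, carrying the whole C11–C16 side chain, with C13 from (S)-citronellol. The other is an acyclic (E)-enal, C10=C5, in which CHO = C1, CH3 = C20 and the CMe2–allyl group = C4, C18, C19, C3, C2.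
3. Enabling feature: ring B (C5–C6–C7=C8–C9–C10) is a cyclohexene whose C7=C8 bond lies opposite the C5–C10 fusion bond. On that bond CH3-20 and C4 are cis, and H-5 and C1 are cis, which is the imprint of an (E)-alkene. A ring-A (Z) dienophile could only give the cis-decalin, so ring A is left open.
4. The temporary C7 oxygen drives rate and regiochemistry. It also lets C9 be flattened and rebuilt, so endo/exo does not matter, and it marks the place of the final C7=C8 bond. The CHO group activates the dienophile and then becomes C1.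
5. Order of ring formation: ring B (step 6), then ring A (step 8).

Key step: step 6

Assumption: labdane numbering is used for all intermediates. The (R)-prolinol-derived antipode of the catalyst is taken to expose the required face of the enal (formyl C–H···O model); the mirror-image catalyst is equally available.

## Route

Step 1
Reactants: 1 (S)-citronellol
Product: 2 (S)-citronellyl tert-butyldimethylsilyl ether
Conditions: TBSCl, imidazole, DMF, rt
Reagents that add atoms: tert-butyldimethylsilyl chloride, CC(C)(C)[Si](C)(C)Cl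
Why: Silyl ether protection of the primary alcohol is routine, touches no stereocentre (C13 comes from the chiral pool) and gives a group that survives ylides, Lewis acid and Li/NH3.

Step 2
Reactants: 2 (S)-citronellyl tert-butyldimethylsilyl ether
Product: 4 (4S)-6-(tert-butyldimethylsilyloxy)-4-methylhexanal, via secondary ozonide 3 (not isolated)
Conditions: O3, CH2Cl2, −78 °C; then Me2S, −78 °C → rt
Reagents that add atoms: ozone, [O-][O+]=O
Why: Ozonolysis with reductive work-up cleaves the only C=C bond and makes C9 the aldehyde carbon, while C13 is remote and not epimerisable.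

Step 3
Reactants: 4 (4S)-6-(tert-butyldimethylsilyloxy)-4-methylhexanal; 5 3-(triphenyl-λ5-phosphanylidene)butan-2-one
Product: 6 (3E,7S)-9-(tert-butyldimethylsilyloxy)-3,7-dimethylnon-3-en-2-one
Conditions: toluene, 100 °C
Reagents that add atoms: none
Why: Wittig olefination with a ketone-stabilised, α-branched ylide should give the (E)-trisubstituted enone and brings in C6, C7, C8 and C17.

Step 4
Reactants: 6 (3E,7S)-9-(tert-butyldimethylsilyloxy)-3,7-dimethylnon-3-en-2-one
Product: 7 (3E,7S)-2,9-bis(tert-butyldimethylsilyloxy)-3,7-dimethylnona-1,3-diene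
Conditions: TBSOTf, Et3N, CH2Cl2, 0 °C
Reagents that add atoms: tert-butyldimethylsilyl triflate, CC(C)(C)[Si](C)(C)OS(=O)(=O)C(F)(F)F
Why: Soft enolisation (silyl triflate/amine) deprotonates the acetyl CH3 and gives the cross-conjugated 2-silyloxy-1,3-diene without touching the (E)-C8=C9 bond.

Step 5
Reactants: 8 2,2-dimethylpent-4-enal; 9 2-(triphenyl-λ5-phosphanylidene)propanal
Product: 10 (2E)-2,4,4-trimethylhepta-2,6-dienal
Conditions: toluene, reflux
Reagents that add atoms: none
Why: Wittig olefination of the non-enolisable α-quaternary aldehyde with the formyl-stabilised ylide should give the (E)-enal, the geometry that later becomes the trans ring fusion.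

Step 6
Reactants: 7 (3E,7S)-2,9-bis(tert-butyldimethylsilyloxy)-3,7-dimethylnona-1,3-diene; 10 (2E)-2,4,4-trimethylhepta-2,6-dienal
Product: 11 (1R,2S,6R)-4-(tert-butyldimethylsilyloxy)-2-[(3S)-5-(tert-butyldimethylsilyloxy)-3-methylpentyl]-1,3-dimethyl-6-(2-methylpent-4-en-2-yl)cyclohex-3-ene-1-carbaldehyde (ring B; CH3-20 cis to the tert-alkyl group on C5, CHO cis to H-5, C9 side chain cis to CHO)
Conditions: B-o-tolyl oxazaborolidine from (R)-α,α-diphenylprolinol (20 mol %), Tf2NH (18 mol %), CH2Cl2, −40 → −20 °C
Reagents that add atoms: none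
Why: The step is a concerted but asynchronous, suprafacial [4π+2π] cycloaddition (normal-electron-demand Diels–Alder reaction) between the HOMO of the 2-silyloxydiene and the LUMO of the enal bound to the cationic oxazaborolidine, and the closest known reaction type is the oxazaborolidinium-catalysed Diels–Alder reaction of 2-silyloxy-1,3-dienes with α-methyl-β-substituted enals of the tiglic aldehyde class. Ring B closes in one six-membered boat-like transition state that makes C5–C6 (leading bond) and C9–C10 (lagging bond) on one face of each partner. The C7 silyloxy group places the largest HOMO coefficient on the unsubstituted terminus C6, which bonds to the β-carbon C5, so the substituted terminus C9 meets C10. The relative configuration of C5 and C10 follows from the (E)-geometry of 10 (CH3 and the tert-alkyl group stay cis, CHO and H stay cis), which is the latent trans ring fusion, and their absolute configuration follows from the catalyst, whose aryl group shields one face of the s-trans enal held by B–O coordination and a formyl C–H···O contact. C9 is set by the endo rule together with the exo preference of the bulky C5 substituent (side chain cis to CHO, that is 9-epi), which is harmless because C9 is flattened in step 9 and rebuilt in step 10. Chemoselectivity holds because C5=C10 is the only activated π-bond of 10 (the allyl terminus is inert) and the resulting tetrasubstituted silyl enol ether is stable under the conditions.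

Step 7
Reactants: 11 ring-B aldehyde
Product: 12 ring-B triene (11 with CHO replaced by CH=CH2, all configurations unchanged)
Conditions: Ph3PCH3Br, KOt-Bu, THF, 0 °C
Reagents that add atoms: methyltriphenylphosphonium bromide, C[P+](c1ccccc1)(c1ccccc1)c1ccccc1.[Br-]
Why: Wittig methylenation of the non-enolisable neopentyl aldehyde turns C1 into a vinyl carbon without touching a stereocentre or the silyl ethers.

Step 8
Reactants: 12 ring-B triene
Product: 13 (13S)-7,15-bis(tert-butyldimethylsilyloxy)-9-epi-ent-labda-1,7-diene (trans-fused, H-5 anti to CH3-20, C9 side chain anti to CH3-20)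
Conditions: Grubbs second-generation catalyst (5 mol %), CH2Cl2, 40 °C
Reagents that add atoms: none
Why: Ring-closing metathesis of the two monosubstituted alkenes, which sit trans on ring B, closes ring A as a trans-fused cyclohexene with loss of ethene, and the tetrasubstituted enol ether is inert to the ruthenium carbene.

Step 9
Reactants: 13 (13S)-7,15-bis(tert-butyldimethylsilyloxy)-9-epi-ent-labda-1,7-diene
Product: 14 (13S)-15-(tert-butyldimethylsilyloxy)-ent-labda-1,8-dien-7-one
Conditions: Pd(OAc)2 (1.1 equiv), MeCN, 40 °C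
Reagents that add atoms: none
Why: In the Saegusa–Ito oxidation the oxa-π-allylpalladium species loses the C9 hydrogen by β-hydride elimination and gives the conjugated tetrasubstituted enone, which erases the wrong C9 centre.

Step 10
Reactants: 14 (13S)-15-(tert-butyldimethylsilyloxy)-ent-labda-1,8-dien-7-one
Product: 16 (13S)-15-(tert-butyldimethylsilyloxy)-ent-labda-1,7-dien-7-yl triflate, via lithium enolate 15 (not isolated)
Conditions: Li, NH3(l)/THF, t-BuOH (1 equiv), −78 °C; NH3 evaporated; PhNTf2, THF, 0 °C
Reagents that add atoms: N-phenylbis(trifluoromethanesulfonimide), O=S(=O)(N(c1ccccc1)S(=O)(=O)C(F)(F)F)C(F)(F)F; lithium, [Li] (kept only in 15)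
Why: In this dissolving-metal (Birch-type) enone reduction with regiospecific enolate trapping, C9 is protonated axially, anti to the axial C10 methyl group, so the side chain becomes equatorial (correct C9), and the C7=C8 enolate is O-sulfonylated exactly where the target has its double bond.

Step 11
Reactants: 16 (13S)-15-(tert-butyldimethylsilyloxy)-ent-labda-1,7-dien-7-yl triflate
Product: 18 (2R,13S)-15-(tert-butyldimethylsilyloxy)-2-hydroxy-ent-labd-7-en-7-yl triflate, via B-alkyl-9-BBN adduct 17 (not isolated)
Conditions: 9-BBN, THF, rt → 50 °C; then H2O2, pH 7 buffer, 0 °C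
Reagents that add atoms: 9-borabicyclo[3.3.1]nonane, B1C2CCCC1CCC2 (boron kept only in 17); hydrogen peroxide, OO
Why: In the Brown hydroboration–oxidation boron goes to C2 because C1 is neopentyl and flanked by C11, it attacks from the face opposite the axial methyl groups on C10 and C4 (equatorial 2-OH after retentive oxidation), and the electron-poor tetrasubstituted enol triflate is left alone.

Step 12
Reactants: 18 (2R,13S)-15-(tert-butyldimethylsilyloxy)-2-hydroxy-ent-labd-7-en-7-yl triflate
Product: 19 (2R,13S)-15-(tert-butyldimethylsilyloxy)-ent-labd-7-en-2-ol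
Conditions: Pd(OAc)2 (5 mol %), PPh3, HCO2H, Et3N, DMF, 60 °C
Reagents that add atoms: none
Why: Palladium-catalysed formate hydrogenolysis of the enol triflate (oxidative addition, decarboxylation of the formate, reductive elimination) replaces OTf by H without moving the C7=C8 bond and tolerates the free alcohol and the silyl ether.

Step 13
Reactants: 19 (2R,13S)-15-(tert-butyldimethylsilyloxy)-ent-labd-7-en-2-ol
Product: 21 (2R,5R,9R,10R,13S)-labd-7-ene-2,15-diyl diacetate, via diol 20 (not isolated)
Conditions: TBAF, THF, rt; then Ac2O, Et3N, DMAP (cat.), rt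
Reagents that add atoms: acetic anhydride, CC(=O)OC(C)=O
Why: Fluoride-induced desilylation followed by DMAP-catalysed acetylation esterifies both hydroxyl groups under neutral to basic conditions that touch neither a stereocentre nor the trisubstituted alkene.

## Compound list

1 | (S)-citronellol | OCC[C@@H](C)CCC=C(C)C | starting material
2 | (S)-citronellyl TBS ether | CC(C)(C)[Si](C)(C)OCC[C@@H](C)CCC=C(C)C | intermediate
3 | secondary ozonide of 2 (trioxolane carbon as epimers) | CC(C)(C)[Si](C)(C)OCC[C@@H](C)CCC1OOC(C)(C)O1 | intermediate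
4 | (4S)-6-(tert-butyldimethylsilyloxy)-4-methylhexanal | CC(C)(C)[Si](C)(C)OCC[C@@H](C)CCC=O | intermediate
5 | 3-(triphenyl-λ5-phosphanylidene)butan-2-one | CC(=O)C(C)=P(c1ccccc1)(c1ccccc1)c1ccccc1 | starting material
6 | (3E,7S)-9-(tert-butyldimethylsilyloxy)-3,7-dimethylnon-3-en-2-one | CC(C)(C)[Si](C)(C)OCC[C@@H](C)CC/C=C(\C)C(C)=O | intermediate
7 | (3E,7S)-2,9-bis(tert-butyldimethylsilyloxy)-3,7-dimethylnona-1,3-diene | CC(C)(C)[Si](C)(C)OCC[C@@H](C)CC/C=C(\C)C(=C)O[Si](C)(C)C(C)(C)C | intermediate
8 | 2,2-dimethylpent-4-enal | C=CCC(C)(C)C=O | starting material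
9 | 2-(triphenyl-λ5-phosphanylidene)propanal | CC(C=O)=P(c1ccccc1)(c1ccccc1)c1ccccc1 | starting material
10 | (2E)-2,4,4-trimethylhepta-2,6-dienal | C=CCC(C)(C)/C=C(\C)C=O | intermediate
11 | Diels–Alder adduct, ring-B aldehyde | CC(C)(C)[Si](C)(C)OCC[C@@H](C)CC[C@H]1C(C)=C(O[Si](C)(C)C(C)(C)C)C[C@H](C(C)(C)CC=C)[C@@]1(C)C=O | intermediate
12 | ring-B triene | CC(C)(C)[Si](C)(C)OCC[C@@H](C)CC[C@H]1C(C)=C(O[Si](C)(C)C(C)(C)C)C[C@H](C(C)(C)CC=C)[C@@]1(C)C=C | intermediate
13 | (13S)-7,15-bis(tert-butyldimethylsilyloxy)-9-epi-ent-labda-1,7-diene | CC(C)(C)[Si](C)(C)OCC[C@@H](C)CC[C@H]1C(C)=C(O[Si](C)(C)C(C)(C)C)C[C@@H]2C(C)(C)CC=C[C@@]12C | intermediate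
14 | (13S)-15-(tert-butyldimethylsilyloxy)-ent-labda-1,8-dien-7-one | CC(C)(C)[Si](C)(C)OCC[C@@H](C)CCC1=C(C)C(=O)C[C@@H]2C(C)(C)CC=C[C@@]12C | intermediate
15 | lithium C7=C8 enolate | CC(C)(C)[Si](C)(C)OCC[C@@H](C)CC[C@@H]1C(C)=C([O-])C[C@@H]2C(C)(C)CC=C[C@@]12C.[Li+] | intermediate
16 | (13S)-15-(tert-butyldimethylsilyloxy)-ent-labda-1,7-dien-7-yl triflate | CC(C)(C)[Si](C)(C)OCC[C@@H](C)CC[C@@H]1C(C)=C(OS(=O)(=O)C(F)(F)F)C[C@@H]2C(C)(C)CC=C[C@@]12C | intermediate
17 | C2 B-alkyl-9-BBN adduct | CC(C)(C)[Si](C)(C)OCC[C@@H](C)CC[C@@H]1C(C)=C(OS(=O)(=O)C(F)(F)F)C[C@@H]2C(C)(C)C[C@@H](B3C4CCCC3CCC4)C[C@@]12C | intermediate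
18 | (2R,13S)-15-(tert-butyldimethylsilyloxy)-2-hydroxy-ent-labd-7-en-7-yl triflate | CC(C)(C)[Si](C)(C)OCC[C@@H](C)CC[C@@H]1C(C)=C(OS(=O)(=O)C(F)(F)F)C[C@@H]2C(C)(C)C[C@@H](O)C[C@@]12C | intermediate
19 | (2R,13S)-15-(tert-butyldimethylsilyloxy)-ent-labd-7-en-2-ol | CC(C)(C)[Si](C)(C)OCC[C@@H](C)CC[C@@H]1C(C)=CC[C@@H]2C(C)(C)C[C@@H](O)C[C@@]12C | intermediate
20 | (2R,5R,9R,10R,13S)-labd-7-ene-2,15-diol | OCC[C@@H](C)CC[C@@H]1C(C)=CC[C@@H]2C(C)(C)C[C@@H](O)C[C@@]12C | intermediate
21 | (2R,5R,9R,10R,13S)-labd-7-ene-2,15-diyl diacetate | CC(=O)OCC[C@@H](C)CC[C@@H]1C(C)=CC[C@@H]2C(C)(C)C[C@@H](OC(C)=O)C[C@@]12C | target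

## Step count and risks

Total steps: 13. Longest linear sequence: 12 steps (1–4, then 6–13).

**Step 6.** The quaternary carbon next to C5 shields both faces of the dienophile, so the cycloaddition may be slow. Desilylation or Mukaiyama–Michael addition of the diene, and a leak through the uncatalysed, non-selective pathway, could then take over.
The fallback takes the steric load out of the cycloaddition and builds the quaternary carbon afterwards.
- It sets out from 7, which is combined under the same catalyst with commercial ethyl (2E)-3-methyl-4-oxobut-2-enoate F1. This is a doubly activated, unhindered dienophile of the same (E)-geometry, and it should give the ester aldehyde F2.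
- Wittig methylenation gives the vinyl ester F3.
- Excess MeMgBr/CeCl3 gives the tertiary alcohol F4.
- Methyl chlorooxoacetate/DMAP gives the tert-alkyl methyl oxalate F5.
- Keck radical allylation (allyltributylstannane, AIBN, benzene, 80 °C) forms the C3–C4 bond, and the route is rejoined at 12.

**Step 9.** β-Hydride elimination may go toward the C8 methyl group instead of C9–H, or the enol ether may simply be protodesilylated.
The fallback replaces the palladium elimination by an ionic sequence. It sets out from 13. NBS (THF, −78 °C) attacks the far more nucleophilic enol ether and gives the 8-bromo-7-ketone F6 (C8 epimers, inconsequential). Dehydrobromination under equilibrating conditions (LiBr, Li2CO3, DMF, 120 °C) should give the more substituted endocyclic enone, and the route is rejoined at 14.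

**Step 11.** The hindered C1=C2 bond may react sluggishly, or boron may leak to C1.
The fallback delivers oxygen first and hydrogen second. It sets out from 16. m-CPBA (CH2Cl2, 0 °C) epoxidises the only electron-rich alkene from the face opposite the axial methyl groups and gives the 1,2-epoxide F7. Titanium(III)-mediated reductive opening (Cp2TiCl2, Mn, collidine·HCl, 1,4-cyclohexadiene, THF) breaks the C1–O bond at the more congested carbon. This leaves the oxygen on C2 with retention, and the route is rejoined at 18.

## Further compounds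

F1 | step 6 | ethyl (2E)-3-methyl-4-oxobut-2-enoate | CCOC(=O)/C=C(\C)C=O
F2 | step 6 | ring-B ester aldehyde (CO2Et on C5 cis to CH3-20) | CC(C)(C)[Si](C)(C)OCC[C@@H](C)CC[C@H]1C(C)=C(O[Si](C)(C)C(C)(C)C)C[C@H](C(=O)OCC)[C@@]1(C)C=O
F3 | step 6 | ring-B vinyl ester | CC(C)(C)[Si](C)(C)OCC[C@@H](C)CC[C@H]1C(C)=C(O[Si](C)(C)C(C)(C)C)C[C@H](C(=O)OCC)[C@@]1(C)C=C
F4 | step 6 | ring-B tertiary alcohol (2-hydroxypropan-2-yl on C5) | CC(C)(C)[Si](C)(C)OCC[C@@H](C)CC[C@H]1C(C)=C(O[Si](C)(C)C(C)(C)C)C[C@H](C(C)(C)O)[C@@]1(C)C=C
F5 | step 6 | tert-alkyl methyl oxalate of F4 | CC(C)(C)[Si](C)(C)OCC[C@@H](C)CC[C@H]1C(C)=C(O[Si](C)(C)C(C)(C)C)C[C@H](C(C)(C)OC(=O)C(=O)OC)[C@@]1(C)C=C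
F6 | step 9 | (13S)-8-bromo-15-(tert-butyldimethylsilyloxy)-9-epi-ent-labd-1-en-7-one (C8 epimers) | CC(C)(C)[Si](C)(C)OCC[C@@H](C)CC[C@H]1C(C)(Br)C(=O)C[C@@H]2C(C)(C)CC=C[C@@]12C
F7 | step 11 | (13S)-15-(tert-butyldimethylsilyloxy)-1,2-epoxy-ent-labd-7-en-7-yl triflate (oxirane anti to CH3-20) | CC(C)(C)[Si](C)(C)OCC[C@@H](C)CC[C@@H]1C(C)=C(OS(=O)(=O)C(F)(F)F)C[C@@H]2C(C)(C)C[C@H]3O[C@H]3[C@@]12C
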